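**Assumption:** the target (albaspidin AB) has no stereocentre and no stereogenic double bond, so it is one achiral compound and no stereocontrol is needed; all keto–enol tautomers are treated as the same compound and drawn as in the given SMILES.

## Retrosynthetic overview

1. Cut the C–CH2–C bridge: acetylfilicinic acid 10 (used as its Mannich electrophile) plus butyrylfilicinic acid 13.
2. Both halves come from one filicinic acid 7 and an acyl chloride (O-acylation, then O→C acyl transfer).
3. Ring of 7: one-carbon ring expansion (1,2-shift of a ring carbon onto a diazo-derived carbon) of the cyclopentanetrione 4.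
4. Trione 4: double Claisen condensation of 3-methylbutan-2-one with dimethyl oxalate.
5. Ring order: the five-membered ring is made first, expanded once to the six-membered ring, and that ring is used for both halves.

## Route

Step 1
Reactants: 1 3-methylbutan-2-one; 2 dimethyl oxalate
Product: 4 3,3-dimethylcyclopentane-1,2,4-trione, via diketo ester 3 (not isolated)
Conditions: NaH (3.0 equiv), THF, 0 → 65 °C (ketone added slowly); then 2 M HCl
Reagents that add atoms: none
Why: Crossed Claisen condensation at the methyl group of 1 gives the enolate of 3, and a Dieckmann condensation from the isopropyl carbon onto the remaining ester closes the five-membered ring and forms the quaternary carbon, driven by irreversible deprotonation with NaH and by the stable vinylogous-acid enolate of 4; no stereocentre is formed.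

Step 2
Reactants: 4 3,3-dimethylcyclopentane-1,2,4-trione
Product: 7 filicinic acid (3,5-dihydroxy-4,4-dimethylcyclohexa-2,5-dien-1-one), via silyl enol ether 5 (not isolated), via ring-expanded silyl ketone 6 (not isolated)
Conditions: HN(SiMe3)2 (0.6 equiv), CH2Cl2, 40 °C, evaporate; TMSCHN2 (1.2 equiv), Sc(OTf)3 (5 mol %), toluene, −20 → 0 °C; then 1 M HCl, THF, 25 °C
Reagents that add atoms: trimethylsilyldiazomethane C[Si](C)(C)C=[N+]=[N-] (gives the new ring carbon); hexamethyldisilazane C[Si](C)(C)N[Si](C)(C)C (its silyl group is carried only by 5 and 6)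
Why: Proposed new method: silylation masks the acidic enol as a vinylogous silyl ester, which blocks O-alkylation by the diazo reagent and makes the alkene a poor dipolarophile; trivalent scandium (Sc(OTf)3) then activates the only non-vinylogous ketone of 5 (C3, next to the silyloxy-alkene carbon), TMSCHN2 adds to give a β-oxido diazonium betaine, and loss of N2 with 1,2-shift of the electron-rich silyloxyvinyl ring carbon (favoured over the acyl-bearing quaternary CMe2 carbon) expands the five-membered ring to the six-membered ring with the new carbon between two oxygenated carbons, so that acid hydrolysis of both silyl groups gives 7; the closest known reaction type is the Lewis-acid-catalysed diazoalkane homologation of cyclic ketones (Büchner–Curtius–Schlotterbeck / Tiffeneau–Demjanov-type ring expansion, known also for aryl-fused 1,2-diones), not yet shown on an enol-masked cyclopentane-1,2,4-trione; no stereocentre is formed.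

Step 3
Reactants: 7 filicinic acid; 8 acetyl chloride
Product: 10 acetylfilicinic acid (2-acetyl-3,5-dihydroxy-6,6-dimethylcyclohexa-2,4-dien-1-one), via enol acetate 9 (not isolated)
Conditions: 8 (1.0 equiv), Et3N (2.2 equiv), CH2Cl2, 0 °C; then DMAP (0.2 equiv), 25 °C; 1 M HCl work-up
Reagents that add atoms: none
Why: O-acylation of the enol followed by DMAP-catalysed O→C acyl transfer (Steglich-type rearrangement of an enol ester, the standard route to 2-acyl-1,3-diones) gives the chelated C-acyl triketone, and the first acyl group deactivates the second ring CH so mono-acylation stops cleanly.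

Step 4
Reactants: 7 filicinic acid; 11 butanoyl chloride
Product: 13 butyrylfilicinic acid (2-butanoyl-3,5-dihydroxy-6,6-dimethylcyclohexa-2,4-dien-1-one), via enol butyrate 12 (not isolated)
Conditions: 11 (1.0 equiv), Et3N (2.2 equiv), CH2Cl2, 0 °C; then DMAP (0.2 equiv), 25 °C; 1 M HCl work-up
Reagents that add atoms: none
Why: The same O-acylation and DMAP-catalysed O→C acyl transfer as in step 3, with the same thermodynamic preference for the chelated 2-acyl triketone.

Step 5
Reactants: 10 acetylfilicinic acid; 13 butyrylfilicinic acid
Product: 16 albaspidin AB (target), via Mannich base 14 (not isolated), via methylene trione 15 (not isolated)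
Conditions: 10, CH2(NMe2)2 (1.0 equiv), CH2Cl2, 0 → 25 °C, evaporate; then 13 (1.05 equiv), MeCN, 60 °C; 1 M HCl wash
Reagents that add atoms: bis(dimethylamino)methane CN(C)CN(C)C
Why: A Mannich reaction at the only free ring CH of 10 gives 14, which loses dimethylamine on warming to the quinone-methide-like acceptor 15, and Michael addition of the free ring CH of 13 forms the methylene bridge; making the electrophile from one partner only gives the unsymmetrical dimer, and no stereocentre is formed.

## Compound list

1 | 3-methylbutan-2-one | CC(C)C(C)=O | starting material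
2 | dimethyl oxalate | COC(=O)C(=O)OC | starting material
3 | methyl 5-methyl-2,4-dioxohexanoate (present as its sodium enolate) | CC(C)C(=O)CC(=O)C(=O)OC | intermediate
4 | 3,3-dimethylcyclopentane-1,2,4-trione (largely enolised) | O=C1CC(=O)C(C)(C)C1=O | intermediate
5 | 2,2-dimethyl-4-(trimethylsilyloxy)cyclopent-4-ene-1,3-dione | C[Si](C)(C)OC1=CC(=O)C(C)(C)C1=O | intermediate
6 | 2,2-dimethyl-4-(trimethylsilyl)-5-(trimethylsilyloxy)cyclohex-5-ene-1,3-dione | C[Si](C)(C)OC1=CC(=O)C(C)(C)C(=O)C1[Si](C)(C)C | intermediate
7 | filicinic acid, 3,5-dihydroxy-4,4-dimethylcyclohexa-2,5-dien-1-one | CC1(C)C(O)=CC(=O)C=C1O | intermediate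
8 | acetyl chloride | CC(Cl)=O | starting material
9 | 5-hydroxy-4,4-dimethyl-3-oxocyclohexa-1,5-dien-1-yl acetate | CC(=O)OC1=CC(=O)C(C)(C)C(O)=C1 | intermediate
10 | acetylfilicinic acid, 2-acetyl-3,5-dihydroxy-6,6-dimethylcyclohexa-2,4-dien-1-one | CC(=O)C1=C(O)C=C(O)C(C)(C)C1=O | intermediate
11 | butanoyl chloride | CCCC(Cl)=O | starting material
12 | 5-hydroxy-4,4-dimethyl-3-oxocyclohexa-1,5-dien-1-yl butanoate | CCCC(=O)OC1=CC(=O)C(C)(C)C(O)=C1 | intermediate
13 | butyrylfilicinic acid, 2-butanoyl-3,5-dihydroxy-6,6-dimethylcyclohexa-2,4-dien-1-one | CCCC(=O)C1=C(O)C=C(O)C(C)(C)C1=O | intermediate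
14 | 2-acetyl-4-[(dimethylamino)methyl]-3,5-dihydroxy-6,6-dimethylcyclohexa-2,4-dien-1-one | CC(=O)C1=C(O)C(CN(C)C)=C(O)C(C)(C)C1=O | intermediate
15 | 2-acetyl-3-hydroxy-6,6-dimethyl-4-methylidenecyclohex-2-ene-1,5-dione | CC(=O)C1=C(O)C(=C)C(=O)C(C)(C)C1=O | intermediate
16 | albaspidin AB: CH2 links C4 of acetylfilicinic acid 10 to C4 of butyrylfilicinic acid 13 | CCCC(=O)C1=C(O)C(CC2=C(O)C(C)(C)C(=O)C(C(C)=O)=C2O)=C(O)C(C)(C)C1=O | target

## Summary

Total step count: 5.
Longest linear sequence: 4 steps (1 → 4 → 7 → 10 or 13 → 16).

Three steps most likely to fail: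

**Step 2 (the proposed new ring expansion).** It can fail through migration of the quaternary carbon instead of the silyloxyvinyl carbon, epoxide formation from the betaine, or dipolar addition of the diazo reagent to the alkene. The fallback uses only known chemistry, sets out from compound 1 and comes back at compound 7. Ketone 1 is carbomethoxylated at its methyl group (NaH, dimethyl carbonate, THF, reflux) to methyl 4-methyl-3-oxopentanoate F3. The dianion of F3 (NaH, then n-BuLi, THF, 0 °C) is acylated at the tertiary γ-carbon with N-methoxy-N-methylacetamide to give methyl 4,4-dimethyl-3,5-dioxohexanoate F4. A dimedone-type intramolecular Claisen condensation of F4 (NaOMe, MeOH, reflux; methyl-ketone enolate onto the ester) closes the six-membered ring directly to 7.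

**Step 1 (Dieckmann closure that must form the quaternary carbon through a dianion).** It may stall at 3 or give over-oxalylation. The fallback reverses the order of the two C–C bond formations, sets out from compound 1 and comes back at compound 4. Ketone 1 is converted under thermodynamic conditions (Me3SiCl, NaI, Et3N, MeCN) into the tetrasubstituted silyl enol ether 3-methyl-2-(trimethylsilyloxy)but-2-ene F1. Mukaiyama-type C-acylation of F1 with methyl chlorooxoacetate (ZnCl2, CH2Cl2, −78 → 0 °C) makes the quaternary carbon first and gives methyl 3,3-dimethyl-2,4-dioxopentanoate F2. LiN(SiMe3)2 (2.1 equiv, THF, −78 → 0 °C) then closes the kinetic methyl-ketone enolate onto the ester to give 4.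

**Step 5 (unsymmetrical methylene coupling).** The risks are incomplete Mannich formation and base-induced exchange of the halves, which would give the two symmetric dimers. The fallback sets out from compound 10 and comes back at compound 16. Compound 10 is condensed with aqueous formaldehyde and PhSO2Na (HCO2H, EtOH/H2O, 25 °C) to the isolable, purifiable sulfone 2-acetyl-3,5-dihydroxy-6,6-dimethyl-4-[(phenylsulfonyl)methyl]cyclohexa-2,4-dien-1-one F5. Treating F5 with 13 and i-Pr2NEt in CH2Cl2 at 0 °C eliminates sulfinate to 15 under mild, amine-free conditions, and 13 traps it to give 16.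

Further compounds
F1 | step 1 | 3-methyl-2-(trimethylsilyloxy)but-2-ene | CC(C)=C(C)O[Si](C)(C)C
F2 | step 1 | methyl 3,3-dimethyl-2,4-dioxopentanoate | COC(=O)C(=O)C(C)(C)C(C)=O
F3 | step 2 | methyl 4-methyl-3-oxopentanoate | COC(=O)CC(=O)C(C)C
F4 | step 2 | methyl 4,4-dimethyl-3,5-dioxohexanoate | COC(=O)CC(=O)C(C)(C)C(C)=O
F5 | step 5 | 2-acetyl-3,5-dihydroxy-6,6-dimethyl-4-[(phenylsulfonyl)methyl]cyclohexa-2,4-dien-1-one | CC(=O)C1=C(O)C(CS(=O)(=O)c2ccccc2)=C(O)C(C)(C)C1=O
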